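**Strategy.** Everything rests on disconnecting the bond between the ketone carbon C1 and the adjacent cyclobutane CH, C11 (longipinane numbering). The key step closes the cyclohexenone ring across the 1,3-positions of the doubly bridged cyclobutane (C4, C5, C10, C11): SmI2 reduces a C11 iodide and the configurationally labile cyclobutylsamarium acylates an ester tethered from C4, so both iodide epimers funnel into the only bridge that can form. The precursor is an 8-iodobicyclo[4.1.1]octane with an ester side chain, built from eucarvone by asymmetric epoxidation, a lactone relay of configuration, carbenoid closure to a bicyclo[1.1.0]butane and strain-release hydroiodination.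

Key step: step 12

Remark: eucarvone and all numbered reagents are taken as catalogue chemicals; tricyclic compounds use longipinane numbering (C1 ketone, C4 and C11 bridgeheads of the enone bridge, C5 and C10 the other cyclobutane carbons, C7 and C8 oxygenated).

## Route

Step 1
Reactants: 1 eucarvone (2,6,6-trimethylcyclohepta-2,4-dien-1-one); 2 3-chloroperoxybenzoic acid
Product: 3 (1R,7S)-2,2,5-trimethyl-8-oxabicyclo[5.1.0]oct-5-en-4-one
Conditions: (S,S)-Jacobsen catalyst [(S,S)-N,N′-bis(3,5-di-tert-butylsalicylidene)-1,2-cyclohexanediaminomanganese chloride] (5 mol %), N-methylmorpholine N-oxide, CH2Cl2, −78 °C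
Reagents that add atoms: 3-chloroperoxybenzoic acid, OOC(=O)c1cccc(Cl)c1
Why: Jacobsen–Katsuki epoxidation should engage only the electron-richer cis-disubstituted γ,δ-alkene (conjugated and flanked by the quaternary carbon, as in 2,2-dimethylchromenes) and not the electron-poor α,β-alkene, the (S,S)-salen ligand setting both epoxide centres by analogy with the chromene series.

Step 2
Reactants: 3 (1R,7S)-2,2,5-trimethyl-8-oxabicyclo[5.1.0]oct-5-en-4-one; 4 tert-butyl bromoacetate
Product: 5 tert-butyl 2-[(1R,7S)-2,2,5-trimethyl-4-oxo-8-oxabicyclo[5.1.0]oct-5-en-3-yl]acetate (C3 epimer mixture)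
Conditions: LiN(SiMe3)2, THF, −78 °C; then 4, DMPU, −78 to −30 °C
Reagents that add atoms: tert-butyl bromoacetate, CC(C)(C)OC(=O)CBr
Why: Kinetic deprotonation at the only sp3 α-carbon should give the cross-conjugated lithium enolate, whose SN2 alkylation next to a gem-dimethyl carbon is precedented for isophorone-type enolates, and the configuration of the new enolisable C3 centre is left open because step 3 funnels both epimers.

Step 3
Reactants: 5 tert-butyl 2-[(1R,7S)-2,2,5-trimethyl-4-oxo-8-oxabicyclo[5.1.0]oct-5-en-3-yl]acetate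
Product: 7 (1R,5S,6S)-5-hydroxy-3,10,10-trimethyl-7-oxabicyclo[4.3.1]dec-3-ene-2,8-dione, via epoxy keto acid 6 (not isolated)
Conditions: CF3CO2H, CH2Cl2, 0 °C to rt
Reagents that add atoms: none
Why: Acidolysis of the tert-butyl ester followed by acid-catalysed intramolecular epoxide opening (6-exo lactonisation with SN2 inversion at the epoxide carbon next to the quaternary carbon, the only one the carboxyl can reach) should give the trans hydroxy lactone, and because only the epimer with the side chain anti to the epoxide oxygen can attack while the other epimerises through the ketone enol, the bridged lactone fixes the ring stereocentre cis to the lactone oxygen.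

Step 4
Reactants: 7 (1R,5S,6S)-5-hydroxy-3,10,10-trimethyl-7-oxabicyclo[4.3.1]dec-3-ene-2,8-dione; 8 p-toluenesulfonohydrazide
Product: 11 (1S,5S,6S)-5-hydroxy-3,10,10-trimethyl-7-oxabicyclo[4.3.1]dec-2-en-8-one, via tosylhydrazone 9 (not isolated), via allylic diazene 10 (not isolated)
Conditions: TsNHNH2, PPTS (cat.), THF, 60 °C; then catecholborane, CHCl3, 0 °C; then NaOAc·3H2O, 65 °C
Reagents that add atoms: none
Why: In this Kabalka alkene-transposing reduction hydride adds to the C=N carbon of the enone tosylhydrazone, sulfinate loss gives the allylic diazene and its retro-ene hydrogen shift with loss of N2 should move the alkene to C2=C3 and leave a CH2 at C4, creating no stereocentre while the bridged lactone keeps C1 from epimerising.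

Step 5
Reactants: 11 (1S,5S,6S)-5-hydroxy-3,10,10-trimethyl-7-oxabicyclo[4.3.1]dec-2-en-8-one; 12 N,O-dimethylhydroxylamine hydrochloride
Product: 13 2-[(1S,5S,6S)-5,6-dihydroxy-3,7,7-trimethylcyclohept-2-en-1-yl]-N-methoxy-N-methylacetamide
Conditions: Me(MeO)NH·HCl, AlMe3, CH2Cl2, 0 °C to rt
Reagents that add atoms: N,O-dimethylhydroxylamine hydrochloride, CNOC.Cl
Why: Weinreb aminolysis of the lactone by the aluminium amide should be irreversible and touch no stereocentre, releasing the side chain that a bicyclobutane could not accommodate as a lactone.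

Step 6
Reactants: 13 2-[(1S,5S,6S)-5,6-dihydroxy-3,7,7-trimethylcyclohept-2-en-1-yl]-N-methoxy-N-methylacetamide; 14 tert-butyldimethylsilyl trifluoromethanesulfonate
Product: 15 2-[(1S,5S,6S)-5,6-bis(tert-butyldimethylsilyloxy)-3,7,7-trimethylcyclohept-2-en-1-yl]-N-methoxy-N-methylacetamide
Conditions: TBSOTf, 2,6-lutidine, CH2Cl2, 0 °C
Reagents that add atoms: tert-butyldimethylsilyl trifluoromethanesulfonate, CC(C)(C)[Si](C)(C)OS(=O)(=O)C(F)(F)F
Why: Silylation with the silyl triflate should protect both hydroxyls, including the hindered one next to the gem-dimethyl carbon, so that no O–H bond can intercept the carbenoid of step 8.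

Step 7
Reactants: 15 2-[(1S,5S,6S)-5,6-bis(tert-butyldimethylsilyloxy)-3,7,7-trimethylcyclohept-2-en-1-yl]-N-methoxy-N-methylacetamide; 16 2,2,2-trifluoroethyl trifluoroacetate; 17 methanesulfonyl azide
Product: 19 2-diazo-2-[5,6-bis(tert-butyldimethylsilyloxy)-3,7,7-trimethylcyclohept-2-en-1-yl]-N-methoxy-N-methylacetamide, via trifluoroacetyl amide 18 (not isolated)
Conditions: LiN(i-Pr)2, THF, −78 °C; 16; then 17, Et3N, H2O, MeCN, rt
Reagents that add atoms: methanesulfonyl azide, CS(=O)(=O)N=[N+]=[N-]
Why: Danheiser detrifluoroacetylative diazo transfer (a Regitz-type transfer) should activate the only enolisable CH2 as its trifluoroacetyl derivative and then install the diazo group there with loss of the trifluoroacetyl group, leaving the ring stereocentres untouched.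

Step 8
Reactants: 19 2-diazo-2-[5,6-bis(tert-butyldimethylsilyloxy)-3,7,7-trimethylcyclohept-2-en-1-yl]-N-methoxy-N-methylacetamide
Product: 20 N-methoxy-N,2,6,6-tetramethyl-4,5-bis(tert-butyldimethylsilyloxy)tricyclo[5.1.0.0(2,8)]octane-8-carboxamide
Conditions: Rh2(O2CCMe3)4 (1 mol %), toluene, −78 °C to rt, slow addition of 19
Reagents that add atoms: none
Why: Rhodium-carbenoid intramolecular cyclopropanation of an α-allyl-α-diazo carbonyl compound (the known route to bicyclo[1.1.0]butanes) should deliver the carbenoid carbon to the trisubstituted ring alkene from the only face its one-atom tether allows, so the existing ring stereocentre dictates the configuration of the new cage centres, while the bulky carboxylate ligands and low temperature disfavour the competing 1,2-hydride shift.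

Step 9
Reactants: 20 N-methoxy-N,2,6,6-tetramethyl-4,5-bis(tert-butyldimethylsilyloxy)tricyclo[5.1.0.0(2,8)]octane-8-carboxamide; 21 methylmagnesium bromide
Product: 22 1-[4,5-bis(tert-butyldimethylsilyloxy)-2,6,6-trimethyltricyclo[5.1.0.0(2,8)]oct-8-yl]ethanone
Conditions: MeMgBr, THF, −78 to 0 °C
Reagents that add atoms: methylmagnesium bromide, C[Mg]Br
Why: Weinreb ketone synthesis should stop at the chelated tetrahedral intermediate and give the methyl ketone, the hard Grignard reagent adding to the carbonyl group and not across the strained central bond.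

Step 10
Reactants: 22 1-[4,5-bis(tert-butyldimethylsilyloxy)-2,6,6-trimethyltricyclo[5.1.0.0(2,8)]oct-8-yl]ethanone; 23 hydrogen iodide
Product: 24 1-[3,4-bis(tert-butyldimethylsilyloxy)-8-iodo-1,5,5-trimethylbicyclo[4.1.1]oct-7-yl]ethanone (acetyl anti to the four-carbon bridge)
Conditions: HI (57% aq., 1.2 equiv), CH2Cl2, 0 °C to rt
Reagents that add atoms: hydrogen iodide, I
Why: In this strain-release hydroiodination of an acyl bicyclobutane iodide attacks the unsubstituted bridgehead from the rear of the central bond and the resulting enol ketonises reversibly under the acid, so the acetyl group should settle in the less hindered position anti to the four-carbon bridge, the geometry the later bridge requires.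

Step 11
Reactants: 24 1-[3,4-bis(tert-butyldimethylsilyloxy)-8-iodo-1,5,5-trimethylbicyclo[4.1.1]oct-7-yl]ethanone; 25 1-methoxy-1-(trimethylsilyloxy)ethene
Product: 26 methyl 3-[3,4-bis(tert-butyldimethylsilyloxy)-8-iodo-1,5,5-trimethylbicyclo[4.1.1]oct-7-yl]-3-(trimethylsilyloxy)butanoate (carbinol epimer mixture)
Conditions: 25, Tf2NH (5 mol %), CH2Cl2, −78 °C
Reagents that add atoms: 1-methoxy-1-(trimethylsilyloxy)ethene, COC(=C)O[Si](C)(C)C
Why: Mukaiyama aldol addition with silyl transfer adds the acetate unit to the methyl ketone without base, so the γ-iodo ketone cannot re-close to the bicyclobutane, and the new silyloxy-bearing centre may form as a mixture because step 13 erases it.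

Step 12
Reactants: 26 methyl 3-[3,4-bis(tert-butyldimethylsilyloxy)-8-iodo-1,5,5-trimethylbicyclo[4.1.1]oct-7-yl]-3-(trimethylsilyloxy)butanoate
Product: 27 7,8-bis(tert-butyldimethylsilyloxy)-3-(trimethylsilyloxy)longipinan-1-one
Conditions: SmI2 (2.5 equiv), Fe(acac)3 (5 mol %), THF, −30 °C to rt
Reagents that add atoms: none
Why: SmI2 transfers one electron to the carbon–iodine bond of 26 to give a cyclobutyl radical that is reduced again to a cyclobutylsamarium species, which adds to the ester carbonyl held above the four-membered ring by the side chain and expels methoxide, forming the C1–C11 bond of ketone 27. The closest known reaction type is the SmI2-promoted intramolecular nucleophilic acyl substitution of iodo esters (an intramolecular Barbier-type acylation). The one ring closed is the six-membered ketone ring, formed in the 6-exo-trig mode across the 1,3-positions of the cyclobutane to give the bicyclo[3.1.1]heptanone unit. The new stereocentre C11 is fixed by the cage, because only a bond on the face anti to the four-carbon bridge can span to the C4 side chain, and the radical and the organosamarium species invert freely, so both iodide epimers converge on one product. The step needs acylation to outrun hydrogen transfer to C11 and over-reduction, which the cis-1,3 proximity of the ester, the absence of acidic O–H groups and the slow reduction of a hindered ketone by SmI2 without additives should secure.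

Step 13
Reactants: 27 7,8-bis(tert-butyldimethylsilyloxy)-3-(trimethylsilyloxy)longipinan-1-one
Product: 28 7,8-bis(tert-butyldimethylsilyloxy)longipin-2-en-1-one
Conditions: DBU, toluene, 80 °C
Reagents that add atoms: none
Why: In this E1cB elimination DBU can enolise only towards C2 because C11 is a bridgehead, and loss of trimethylsilanolate from C3 should give the conjugated enone without the cationic intermediates that would trigger Wagner–Meerwein shifts of the cyclobutylcarbinyl system.

Step 14
Reactants: 28 7,8-bis(tert-butyldimethylsilyloxy)longipin-2-en-1-one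
Product: 29 7,8-dihydroxylongipin-2-en-1-one
Conditions: HF·pyridine, THF, 0 °C to rt
Reagents that add atoms: none
Why: Fluoride-mediated desilylation under mildly acidic conditions should free both hydroxyls and leave the enone and the cage untouched, the C4 bridgehead being unable to epimerise.

Step 15
Reactants: 29 7,8-dihydroxylongipin-2-en-1-one; 30 isobutyryl chloride
Product: 31 7-hydroxy-8-isobutyryloxylongipin-2-en-1-one
Conditions: i-PrCOCl (1.05 equiv), 2,4,6-collidine, CH2Cl2, −40 to 0 °C
Reagents that add atoms: isobutyryl chloride, CC(C)C(Cl)=O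
Why: Sterically controlled monoacylation should select the C8 hydroxyl flanked by a CH2 group over the neopentyl C7 hydroxyl next to the gem-dimethyl carbon.

Step 16
Reactants: 31 7-hydroxy-8-isobutyryloxylongipin-2-en-1-one; 32 angelic acid
Product: 33 7-angeloyloxy-8-isobutyryloxylongipin-2-en-1-one (CNP0286736.1)
Conditions: 32, 2,4,6-Cl3C6H2COCl, Et3N, toluene, rt; then 31, 80 °C
Reagents that add atoms: angelic acid, C/C=C(/C)C(O)=O
Why: Yamaguchi-type esterification through the mixed 2,4,6-trichlorobenzoic anhydride without a nucleophilic catalyst is the established way to acylate hindered alcohols with angelic acid while keeping the Z alkene from isomerising to the tiglate.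

## Compound list

1 | eucarvone (2,6,6-trimethylcyclohepta-2,4-dien-1-one) | CC1=CC=CC(C)(C)CC1=O | starting material
2 | 3-chloroperoxybenzoic acid | OOC(=O)c1cccc(Cl)c1 | starting material
3 | (1R,7S)-2,2,5-trimethyl-8-oxabicyclo[5.1.0]oct-5-en-4-one | CC1=C[C@@H]2O[C@@H]2C(C)(C)CC1=O | intermediate
4 | tert-butyl bromoacetate | CC(C)(C)OC(=O)CBr | starting material
5 | tert-butyl 2-[(1R,7S)-2,2,5-trimethyl-4-oxo-8-oxabicyclo[5.1.0]oct-5-en-3-yl]acetate, both C3 epimers | CC1=C[C@@H]2O[C@@H]2C(C)(C)C(CC(=O)OC(C)(C)C)C1=O | intermediate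
6 | 2-[(1R,7S)-2,2,5-trimethyl-4-oxo-8-oxabicyclo[5.1.0]oct-5-en-3-yl]acetic acid | CC1=C[C@@H]2O[C@@H]2C(C)(C)C(CC(=O)O)C1=O | intermediate
7 | (1R,5S,6S)-5-hydroxy-3,10,10-trimethyl-7-oxabicyclo[4.3.1]dec-3-ene-2,8-dione (5-OH trans to the lactone oxygen on C6) | O=C1C[C@H]2C(=O)C(C)=C[C@H](O)[C@@H](O1)C2(C)C | intermediate
8 | p-toluenesulfonohydrazide | Cc1ccc(cc1)S(=O)(=O)NN | starting material
9 | C2 tosylhydrazone of 7 | O=C1C[C@H]2C(=NNS(=O)(=O)c3ccc(C)cc3)C(C)=C[C@H](O)[C@@H](O1)C2(C)C | intermediate
10 | 2-diazenyl-5-hydroxy-3,10,10-trimethyl-7-oxabicyclo[4.3.1]dec-3-en-8-one (allylic diazene, C2 unassigned) | O=C1C[C@H]2C(N=N)C(C)=C[C@H](O)[C@@H](O1)C2(C)C | intermediate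
11 | (1S,5S,6S)-5-hydroxy-3,10,10-trimethyl-7-oxabicyclo[4.3.1]dec-2-en-8-one | O=C1C[C@H]2C=C(C)C[C@H](O)[C@@H](O1)C2(C)C | intermediate
12 | N,O-dimethylhydroxylamine hydrochloride | CNOC.Cl | starting material
13 | 2-[(1S,5S,6S)-5,6-dihydroxy-3,7,7-trimethylcyclohept-2-en-1-yl]-N-methoxy-N-methylacetamide | CON(C)C(=O)C[C@H]1C=C(C)C[C@H](O)[C@@H](O)C1(C)C | intermediate
14 | tert-butyldimethylsilyl trifluoromethanesulfonate | CC(C)(C)[Si](C)(C)OS(=O)(=O)C(F)(F)F | starting material
15 | 2-[(1S,5S,6S)-5,6-bis(tert-butyldimethylsilyloxy)-3,7,7-trimethylcyclohept-2-en-1-yl]-N-methoxy-N-methylacetamide | CON(C)C(=O)C[C@H]1C=C(C)C[C@H](O[Si](C)(C)C(C)(C)C)[C@@H](O[Si](C)(C)C(C)(C)C)C1(C)C | intermediate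
16 | 2,2,2-trifluoroethyl trifluoroacetate | FC(F)(F)COC(=O)C(F)(F)F | starting material
17 | methanesulfonyl azide | CS(=O)(=O)N=[N+]=[N-] | starting material
18 | 2-trifluoroacetyl derivative of 15 (new centre unassigned) | CON(C)C(=O)C(C(=O)C(F)(F)F)[C@H]1C=C(C)C[C@H](O[Si](C)(C)C(C)(C)C)[C@@H](O[Si](C)(C)C(C)(C)C)C1(C)C | intermediate
19 | 2-diazo derivative of 15 | CON(C)C(=O)C(=[N+]=[N-])[C@H]1C=C(C)C[C@H](O[Si](C)(C)C(C)(C)C)[C@@H](O[Si](C)(C)C(C)(C)C)C1(C)C | intermediate
20 | N-methoxy-N,2,6,6-tetramethyl-4,5-bis(tert-butyldimethylsilyloxy)tricyclo[5.1.0.0(2,8)]octane-8-carboxamide (bicyclobutane, four-carbon chain bridging its two lateral carbons) | CON(C)C(=O)[C@@]12[C@H]3[C@]1(C)C[C@H](O[Si](C)(C)C(C)(C)C)[C@@H](O[Si](C)(C)C(C)(C)C)C(C)(C)[C@@H]23 | intermediate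
21 | methylmagnesium bromide | C[Mg]Br | starting material
22 | 1-[4,5-bis(tert-butyldimethylsilyloxy)-2,6,6-trimethyltricyclo[5.1.0.0(2,8)]oct-8-yl]ethanone | CC(=O)[C@@]12[C@H]3[C@]1(C)C[C@H](O[Si](C)(C)C(C)(C)C)[C@@H](O[Si](C)(C)C(C)(C)C)C(C)(C)[C@@H]23 | intermediate
23 | hydrogen iodide | I | starting material
24 | 1-[3,4-bis(tert-butyldimethylsilyloxy)-8-iodo-1,5,5-trimethylbicyclo[4.1.1]oct-7-yl]ethanone (acetyl anti, iodine syn to the C2–C5 bridge) | CC(=O)[C@@H]1[C@@]2(C)C[C@H](O[Si](C)(C)C(C)(C)C)[C@@H](O[Si](C)(C)C(C)(C)C)C(C)(C)[C@@H]1[C@@H]2I | intermediate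
25 | 1-methoxy-1-(trimethylsilyloxy)ethene | COC(=C)O[Si](C)(C)C | starting material
26 | methyl 3-[3,4-bis(tert-butyldimethylsilyloxy)-8-iodo-1,5,5-trimethylbicyclo[4.1.1]oct-7-yl]-3-(trimethylsilyloxy)butanoate, both carbinol epimers | COC(=O)CC(C)(O[Si](C)(C)C)[C@@H]1[C@@]2(C)C[C@H](O[Si](C)(C)C(C)(C)C)[C@@H](O[Si](C)(C)C(C)(C)C)C(C)(C)[C@@H]1[C@@H]2I | intermediate
27 | 7,8-bis(tert-butyldimethylsilyloxy)-3-(trimethylsilyloxy)longipinan-1-one, both C3 epimers | C[Si](C)(C)OC1(C)CC(=O)[C@H]2[C@]3(C)C[C@H](O[Si](C)(C)C(C)(C)C)[C@@H](O[Si](C)(C)C(C)(C)C)C(C)(C)[C@H]2[C@H]13 | intermediate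
28 | 7,8-bis(tert-butyldimethylsilyloxy)longipin-2-en-1-one | CC(C)(C)[Si](C)(C)O[C@@H]1[C@@H](O[Si](C)(C)C(C)(C)C)C[C@@]2(C)[C@@H]3C(=O)C=C(C)[C@H]2[C@@H]3C1(C)C | intermediate
29 | 7,8-dihydroxylongipin-2-en-1-one (trans-diol) | O[C@@H]1[C@@H](O)C[C@@]2(C)[C@@H]3C(=O)C=C(C)[C@H]2[C@@H]3C1(C)C | intermediate
30 | isobutyryl chloride | CC(C)C(Cl)=O | starting material
31 | 7-hydroxy-8-isobutyryloxylongipin-2-en-1-one | O[C@@H]1[C@@H](OC(=O)C(C)C)C[C@@]2(C)[C@@H]3C(=O)C=C(C)[C@H]2[C@@H]3C1(C)C | intermediate
32 | angelic acid ((Z)-2-methylbut-2-enoic acid) | C/C=C(/C)C(O)=O | starting material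
33 | (4R,5S,7S,8S,10R,11R)-7-angeloyloxy-8-isobutyryloxylongipin-2-en-1-one, CNP0286736.1 | C/C=C(/C)C(=O)O[C@@H]1[C@@H](OC(=O)C(C)C)C[C@@]2(C)[C@@H]3C(=O)C=C(C)[C@H]2[C@@H]3C1(C)C | target

## Step count and risks

Total step count: 16. Longest linear sequence: 16 steps (fully linear from eucarvone).

Steps most likely to fail:

Step 12 (key step). The cyclobutyl radical or the organosamarium species may be quenched by hydrogen transfer (from THF or by a 1,5-shift from the ester α-CH2) before it acylates, or the new ketone may be reduced further. The fallback sets out from 26 and returns at 27. Transthioesterification with Me2AlSEt (from AlMe3 and EtSH) gives the S-ethyl thioester F1. Zinc insertion (Zn dust, LiCl, THF) into the carbon–iodine bond gives the configurationally labile secondary alkylzinc iodide F2. An intramolecular Fukuyama coupling (PdCl2(PPh3)2 cat., toluene/THF, rt) then closes the same C1–C11 bond under non-reducing conditions to give 27.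

Step 8. A 1,2-hydride shift of the carbenoid, C–H insertion or ylide formation at a silyl ether oxygen may outrun cyclopropanation of the hindered trisubstituted ring alkene. The fallback sets out from 19 and returns at 20. Heating 19 in toluene at 80 °C in the dark should bring about the intramolecular 1,3-dipolar cycloaddition of the diazo group to the ring alkene, giving the tricyclic 1-pyrazoline F3 (2,3-diazabicyclo[3.1.0]hex-2-ene core). Photolysis (350 nm, pentane, −40 °C) then extrudes N2 and the 1,3-diradical closes to the bicyclobutane 20, the classical pyrazoline route to bicyclo[1.1.0]butanes.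

Step 3. Regiocontrol in the acid-mediated epoxide opening may be lost (intermolecular attack at the allylic carbon or rearrangement of the vinyl epoxide), or the unreactive epimer may equilibrate too slowly. The fallback sets out from 1 and returns at 7. Epoxidation of 1 with the (R,R)-Jacobsen catalyst gives the enantiomeric epoxide F4. Acid-catalysed hydrolysis (HClO4 cat., THF/H2O) opens it at the allylic carbon with inversion to the trans-diol F5, which has the diol configuration of the main route. Alkylation of its trilithio derivative (LiN(SiMe3)2, 3.2 equiv, methyl bromoacetate) gives the dihydroxy keto ester F6. DBU in warm toluene lactonises the hindered hydroxyl onto the ester while the ketone α-centre equilibrates, giving 7.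

Further compounds
F1 | step 12 | S-ethyl 3-[3,4-bis(tert-butyldimethylsilyloxy)-8-iodo-1,5,5-trimethylbicyclo[4.1.1]oct-7-yl]-3-(trimethylsilyloxy)butanethioate | CCSC(=O)CC(C)(O[Si](C)(C)C)[C@@H]1[C@@]2(C)C[C@H](O[Si](C)(C)C(C)(C)C)[C@@H](O[Si](C)(C)C(C)(C)C)C(C)(C)[C@@H]1[C@@H]2I
F2 | step 12 | alkylzinc iodide derived from F1 (C8 configuration labile) | CCSC(=O)CC(C)(O[Si](C)(C)C)[C@@H]1[C@@]2(C)C[C@H](O[Si](C)(C)C(C)(C)C)[C@@H](O[Si](C)(C)C(C)(C)C)C(C)(C)[C@@H]1C2[Zn]I
F3 | step 8 | tricyclic 1-pyrazoline from intramolecular cycloaddition of 19 | CON(C)C(=O)[C@@]12N=N[C@@]3(C)C[C@H](O[Si](C)(C)C(C)(C)C)[C@@H](O[Si](C)(C)C(C)(C)C)C(C)(C)[C@@H]1[C@@H]23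
F4 | step 3 | (1S,7R)-2,2,5-trimethyl-8-oxabicyclo[5.1.0]oct-5-en-4-one | CC1=C[C@H]2O[C@H]2C(C)(C)CC1=O
F5 | step 3 | (4S,5S)-4,5-dihydroxy-2,6,6-trimethylcyclohept-2-en-1-one | CC1=C[C@H](O)[C@@H](O)C(C)(C)CC1=O
F6 | step 3 | methyl 2-[(5S,6S)-5,6-dihydroxy-3,7,7-trimethyl-2-oxocyclohept-3-en-1-yl]acetate, both C1 epimers | COC(=O)CC1C(=O)C(C)=C[C@H](O)[C@@H](O)C1(C)C
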